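**Plan** (carotenoid numbering: ring carbons C1–C6, hydroxyprenyl side chain on C2, polyene from C7; primed numbers for the acyclic half)
- Cuts, in order: C11=C12 and C11'=C12' (two Wittig reactions on the C10 trienedial 32); C7=C8, C3'=C4' and C7'=C8' (C5 phosphonate 15); then the ring bonds C3–C4 and C1–C6.
- Enabling feature: in the 1,1,5-trimethylcyclohex-4-ene ring, C1(Me)2–C2H(side chain)–C3H2 is the isopropenyl carbon, the stereocentre and the CH2O carbon of lavandulol, and C4–C5–C6(–C7) is the CH3–C(=O)–CH2(–CO2Me) chain of methyl acetoacetate. The ring is therefore a [3+3] union of a lavandulyl 1,3-bis-electrophile (C3–Br; C1 as the cation of the isopropenyl group) with the acetoacetate 1,3-bis-nucleophile (C4, C6).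
- Forward: 1 → bromide 4 → one-flask annulation to keto ester 8 → C5 methyl (10) → deconjugation to the exo-methylene ester 12 → double-bond shift into the ring (13) → aldehyde 14 → phosphonium salt 19; in parallel 1 → aldehyde 23 → two C5 homologations → salt 31; then 31 + 32 → 33, 33 + 19 → 34, desilylation → 35.
- Stereochemistry: C2 and C2' are carried over unchanged from one enantiomer, (R)-lavandulol. C6 is set cis to the C2 side chain by kinetic protonation of dienolate 11 (step 7) and is not touched by the double-bond shift of step 8. The E alkenes come from SeO2 oxidation, Horner–Wadsworth–Emmons and Wittig reactions with a final equilibration.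

Key step: step 4

Remark: (R)-(−)-lavandulol, the natural enantiomer, is taken as a purchasable chiral-pool alcohol; 15 and 32 are the usual commercial C5 and C10 carotenoid building blocks (TBDPS = tert-butyldiphenylsilyl, TES = triethylsilyl).

**Ring half**

Step 1
Reactants: 1 (R)-lavandulol
Product: 2 (3R)-3-(bromomethyl)-2,6-dimethylhepta-1,5-diene
Conditions: CBr4, PPh3, CH2Cl2, 0 °C
Reagents that add atoms: carbon tetrabromide BrC(Br)(Br)Br
Why: Appel reaction: SN2 displacement of the activated primary alcohol by bromide should leave the neighbouring stereocentre and both alkenes untouched.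

Step 2
Reactants: 2 (R)-lavandulyl bromide
Product: 3 (2E,5R)-5-(bromomethyl)-2,6-dimethylhepta-2,6-dien-1-ol
Conditions: SeO2 (0.3 equiv), t-BuOOH, CH2Cl2, 0 °C → rt
Reagents that add atoms: tert-butyl hydroperoxide CC(C)(C)OO (terminal oxidant; the oxygen is relayed by SeO2 O=[Se]=O)
Why: Catalytic SeO2 allylic oxidation (ene reaction then 2,3-sigmatropic shift) should select the more electron-rich trisubstituted alkene over the isopropenyl group and oxidise its E-methyl group, which fixes the E geometry of the 4-hydroxy-3-methylbut-2-enyl chain.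

Step 3
Reactants: 3 bromo allylic alcohol
Product: 4 tert-butyl{[(2E,5R)-5-(bromomethyl)-2,6-dimethylhepta-2,6-dien-1-yl]oxy}diphenylsilane
Conditions: t-BuPh2SiCl, imidazole, CH2Cl2, 0 °C → rt
Reagents that add atoms: tert-butyl(chloro)diphenylsilane CC(C)(C)[Si](Cl)(c1ccccc1)c1ccccc1
Why: Standard silylation of the primary allylic alcohol; the bulky silyl ether is chosen to survive the dianion, SnCl4, amide base, i-Bu2AlH and HBr steps and to deactivate the neighbouring alkene towards acid.

Step 4
Reactants: 4 silylated lavandulyl bromide; 5 methyl acetoacetate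
Product: 8 methyl (1S,3R)-3-[(2E)-4-(TBDPSO)-3-methylbut-2-en-1-yl]-2,2-dimethyl-6-oxocyclohexane-1-carboxylate, via dianion of methyl acetoacetate 6 (not isolated), via acyclic keto ester 7 (not isolated)
Conditions: 5, NaH, THF, 0 °C; n-BuLi, 0 °C; 4, n-Bu4NI (cat.), 0 °C → rt; HCl/Et2O, −78 °C; solvent switch to CH2Cl2 (no work-up); SnCl4, −20 → 0 °C
Reagents that add atoms: none
Why: The 1,3-dianion 6 is alkylated at its terminal carbon (future C4) by the primary bromide of 4 in an SN2 step that forms C3–C4 and leaves the lavandulyl stereocentre (C2) untouched; after protonation to 7, SnCl4 chelates the β-keto ester as its enol, the acid set free protonates the isopropenyl group in the Markovnikov sense, and the enol carbon (future C6) is alkylated by the tertiary cation (future C1), which closes the ring and creates the gem-dimethyl quaternary carbon. The closest known reaction types are the γ-alkylation of acetoacetate dianions and the SnCl4-mediated cation–olefin cyclisation of alkenyl β-keto esters to 2,2-dimethyl-6-oxocyclohexanecarboxylates, here telescoped into one [3+3] annulation. The single ring closes in a 6-(enol-endo) mode on the nucleophile and exo on the former alkene, whose CH2 becomes the second methyl group. The only new stereocentre, the ester-bearing C6, is a labile β-keto ester position that should settle with the ester equatorial, cis to the C2 side chain, and is erased in step 5, whereas C2 comes unchanged from (R)-lavandulol. The step needs γ- over α-alkylation (secured by the dianion), substitution over elimination (primary bromide, iodide catalysis), C- over O-alkylation (tin chelate), and protonation of the 1,1-disubstituted alkene in preference to the side-chain alkene, which is deactivated by its allylic silyloxy group.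

Step 5
Reactants: 8 ring β-keto ester
Product: 9 methyl (5R)-5-[(2E)-4-(TBDPSO)-3-methylbut-2-en-1-yl]-6,6-dimethyl-2-[(trifluoromethanesulfonyl)oxy]cyclohex-1-ene-1-carboxylate
Conditions: Tf2O, i-Pr2NEt, CH2Cl2, −78 °C
Reagents that add atoms: trifluoromethanesulfonic anhydride O=S(=O)(OS(=O)(=O)C(F)(F)F)C(F)(F)F
Why: O-sulfonylation of the β-keto ester enolate should give the conjugated vinyl triflate regiospecifically and removes the labile C6 stereocentre.

Step 6
Reactants: 9 vinyl triflate
Product: 10 methyl (5R)-5-[(2E)-4-(TBDPSO)-3-methylbut-2-en-1-yl]-2,6,6-trimethylcyclohex-1-ene-1-carboxylate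
Conditions: MeMgBr, Fe(acac)3 (5 mol %), THF/NMP, −30 °C
Reagents that add atoms: methylmagnesium bromide C[Mg]Br
Why: Iron-catalysed cross-coupling of an activated alkenyl triflate with a methyl Grignard reagent should install the C5 methyl group at low temperature without touching the ester or the silyl ether.

Step 7
Reactants: 10 conjugated ring ester
Product: 12 methyl (1R,3R)-3-[(2E)-4-(TBDPSO)-3-methylbut-2-en-1-yl]-2,2-dimethyl-6-methylidenecyclohexane-1-carboxylate, via exocyclic lithium dienolate 11 (not isolated)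
Conditions: LiN(i-Pr)2, THF, −78 → −20 °C; then AcOH in THF, −78 °C
Reagents that add atoms: none
Why: Deconjugative protonation of an ester dienolate: the ester-bound lithium amide removes a proton from the C5 methyl group, the γ-position cis to the ester (the ring C4 methylene is trans and out of reach), and kinetic α-protonation of the cross-conjugated dienolate 11 should deliver the proton axially to C6, anti to the axial C1 methyl group of the chair that keeps the C2 side chain equatorial, so that ester and side chain end up cis and diequatorial.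

Step 8
Reactants: 12 exo-methylene ring ester
Product: 13 methyl (1R,5R)-5-[(2E)-4-(TBDPSO)-3-methylbut-2-en-1-yl]-2,6,6-trimethylcyclohex-2-ene-1-carboxylate
Conditions: RhCl3·3H2O (5 mol %), EtOH, 70 °C
Reagents that add atoms: none
Why: Transition-metal-catalysed alkene isomerisation (hydride addition–elimination): the rhodium hydride formed in ethanol should add to the exocyclic 1,1-disubstituted alkene and eliminate towards the unhindered C4 methylene to give the trisubstituted C4=C5 alkene, while elimination towards C6 would give the twisted tetrasubstituted conjugated isomer and is expected to be slow, so that the C6 configuration is kept and the hindered side-chain alkene is left alone.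

Step 9
Reactants: 13 deconjugated ring ester
Product: 14 (1R,5R)-5-[(2E)-4-(TBDPSO)-3-methylbut-2-en-1-yl]-2,6,6-trimethylcyclohex-2-ene-1-carbaldehyde
Conditions: i-Bu2AlH, CH2Cl2, −78 °C; aq. potassium sodium tartrate work-up
Reagents that add atoms: none
Why: Partial reduction of the hindered ester with i-Bu2AlH at low temperature should stop at the aldehyde because the tetrahedral aluminium hemiacetal is stable until work-up.

Step 10
Reactants: 14 ring aldehyde; 15 ethyl (2E)-4-(diethoxyphosphoryl)-3-methylbut-2-enoate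
Product: 17 ethyl (2E,4E)-5-{(1R,5R)-5-[(2E)-4-(TBDPSO)-3-methylbut-2-en-1-yl]-2,6,6-trimethylcyclohex-2-en-1-yl}-3-methylpenta-2,4-dienoate, via sodium phosphonate carbanion 16 (not isolated)
Conditions: 15, NaH, THF, 0 °C; then 14, −20 °C → rt
Reagents that add atoms: none
Why: Horner–Wadsworth–Emmons olefination with the vinylogous phosphonate should form the C7=C8 double bond with E selectivity and carry the C9=C10 geometry of the reagent.

Step 11
Reactants: 17 ring dienoate
Product: 18 (2E,4E)-5-{(1R,5R)-5-[(2E)-4-(TBDPSO)-3-methylbut-2-en-1-yl]-2,6,6-trimethylcyclohex-2-en-1-yl}-3-methylpenta-2,4-dien-1-ol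
Conditions: i-Bu2AlH, CH2Cl2, −78 °C
Reagents that add atoms: none
Why: 1,2-Reduction of the dienoate with i-Bu2AlH should give the primary dienyl alcohol without affecting the silyl ether or the isolated alkenes.

Step 12
Reactants: 18 ring dienyl alcohol
Product: 19 {(2E,4E)-5-[(1R,5R)-5-((2E)-4-(TBDPSO)-3-methylbut-2-en-1-yl)-2,6,6-trimethylcyclohex-2-en-1-yl]-3-methylpenta-2,4-dien-1-yl}triphenylphosphonium bromide
Conditions: Ph3P·HBr, CH2Cl2, 0 °C → rt
Reagents that add atoms: triphenylphosphine hydrobromide [Br-].[PH+](c1ccccc1)(c1ccccc1)c1ccccc1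
Why: The dienyl alcohol ionises readily and the delocalised cation is captured by Ph3P at the primary terminus (SN1-type phosphonium salt formation), while the bulky silyl ether should survive the brief aprotic acid exposure.

**Acyclic half**

Step 13
Reactants: 1 (R)-lavandulol
Product: 21 (2S)-3-methyl-2-(3-methylbut-2-en-1-yl)butane-1,3-diol, via acetoxymercurio adduct 20 (not isolated)
Conditions: Hg(OAc)2, THF/H2O, 0 °C; then NaBH4, aq. NaOH, 0 °C
Reagents that add atoms: water O; Hg(OAc)2 CC(=O)O[Hg]OC(C)=O (its mercury and acetate stay only in 20)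
Why: Oxymercuration–demercuration should hydrate the 1,1-disubstituted isopropenyl group in the Markovnikov sense faster than the more hindered trisubstituted alkene, giving the tertiary alcohol without touching the stereocentre.

Step 14
Reactants: 21 diol
Product: 22 (2R)-3-hydroxy-3-methyl-2-(3-methylbut-2-en-1-yl)butanal
Conditions: TEMPO (cat.), PhI(OAc)2, CH2Cl2, rt
Reagents that add atoms: none
Why: The oxoammonium (TEMPO) oxidation is selective for the primary alcohol and cannot touch the tertiary one.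

Step 15
Reactants: 22 β-hydroxy aldehyde
Product: 23 (2R)-3-methyl-2-(3-methylbut-2-en-1-yl)-3-[(triethylsilyl)oxy]butanal
Conditions: Et3SiOTf, 2,6-lutidine, CH2Cl2, −78 °C
Reagents that add atoms: triethylsilyl trifluoromethanesulfonate CC[Si](CC)(CC)OS(=O)(=O)C(F)(F)F
Why: Silylation of the tertiary alcohol with the silyl triflate at low temperature blocks retro-aldol cleavage of the β-hydroxy aldehyde in the basic olefination that follows.

Step 16
Reactants: 23 silylated aldehyde; 15 C5 phosphonate
Product: 25 ethyl (2E,4E,6S)-3,9-dimethyl-6-{2-[(triethylsilyl)oxy]propan-2-yl}deca-2,4,8-trienoate, via lithium phosphonate carbanion 24 (not isolated)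
Conditions: 15, LiN(SiMe3)2, THF, −78 °C; then 23, −78 → 0 °C
Reagents that add atoms: none
Why: Horner–Wadsworth–Emmons olefination should form C3'=C4' with E selectivity, and the weakly basic lithium carbanion at low temperature protects the stereocentre next to the aldehyde and avoids β-elimination of the silyloxy group.

Step 17
Reactants: 25 dienoate
Product: 26 (2E,4E,6S)-3,9-dimethyl-6-{2-[(triethylsilyl)oxy]propan-2-yl}deca-2,4,8-trien-1-ol
Conditions: i-Bu2AlH, CH2Cl2, −78 °C
Reagents that add atoms: none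
Why: 1,2-Reduction of the conjugated ester with i-Bu2AlH should give the dienyl alcohol and leave the silyl ether intact.

Step 18
Reactants: 26 dienyl alcohol
Product: 27 (2E,4E,6S)-3,9-dimethyl-6-{2-[(triethylsilyl)oxy]propan-2-yl}deca-2,4,8-trienal
Conditions: MnO2, CH2Cl2, rt
Reagents that add atoms: none
Why: MnO2 oxidises the allylic (dienylic) alcohol selectively to the dienal.

Step 19
Reactants: 27 dienal; 15 C5 phosphonate
Product: 29 ethyl (2E,4E,6E,8E,10S)-3,7,13-trimethyl-10-{2-[(triethylsilyl)oxy]propan-2-yl}tetradeca-2,4,6,8,12-pentaenoate, via potassium phosphonate carbanion 28 (not isolated)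
Conditions: 15, KOt-Bu, THF, 0 °C; then 27, −20 °C → rt
Reagents that add atoms: none
Why: A second Horner–Wadsworth–Emmons olefination, here with the more reactive potassium carbanion on the robust dienal, should form C7'=C8' with E selectivity.

Step 20
Reactants: 29 C15 ester
Product: 30 (2E,4E,6E,8E,10S)-3,7,13-trimethyl-10-{2-[(triethylsilyl)oxy]propan-2-yl}tetradeca-2,4,6,8,12-pentaen-1-ol
Conditions: i-Bu2AlH, CH2Cl2, −78 °C
Reagents that add atoms: none
Why: 1,2-Reduction of the conjugated ester with i-Bu2AlH should give the primary polyenyl alcohol.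

Step 21
Reactants: 30 C15 alcohol
Product: 31 [(2E,4E,6E,8E,10S)-3,7,13-trimethyl-10-{2-[(triethylsilyl)oxy]propan-2-yl}tetradeca-2,4,6,8,12-pentaen-1-yl]triphenylphosphonium bromide
Conditions: Ph3P·HBr, CH2Cl2, 0 °C
Reagents that add atoms: triphenylphosphine hydrobromide [Br-].[PH+](c1ccccc1)(c1ccccc1)c1ccccc1
Why: SN1-type phosphonium salt formation at the highly stabilised polyenyl alcohol should be much faster than ionisation of the hindered tertiary silyl ether.

**Assembly**

Step 22
Reactants: 31 acyclic phosphonium salt; 32 (2E,4E,6E)-2,7-dimethylocta-2,4,6-trienedial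
Product: 33 (2E,4E,6E,8E,10E,12E,14E,16E,18S)-2,7,11,15,21-pentamethyl-18-{2-[(triethylsilyl)oxy]propan-2-yl}docosa-2,4,6,8,10,12,14,16,20-nonaenal
Conditions: 32 (3 equiv), NaOMe, MeOH/CH2Cl2, 0 °C → rt
Reagents that add atoms: none
Why: Wittig reaction of the ylide of 31 with an excess of the symmetrical dialdehyde should stop at mono-olefination and form C11'=C12'.

Step 23
Reactants: 33 polyene aldehyde; 19 ring phosphonium salt
Product: 34 (2R,6R,2'S)-2-[(2E)-4-(TBDPSO)-3-methylbut-2-en-1-yl]-2'-(3-methylbut-2-en-1-yl)-1'-(TESO)-3',4'-didehydro-1',2'-dihydro-ε,ψ-carotene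
Conditions: NaOMe, MeOH/CH2Cl2, 0 °C → rt; then I2 (cat.), hexane, daylight
Reagents that add atoms: none
Why: The second Wittig reaction forms C11=C12 and joins the two halves, and iodine-catalysed photo-equilibration should convert Z isomers of the newly formed double bonds into the all-E polyene.

Step 24
Reactants: 34 bis-silyl ether
Product: 35 (2R,6R,2'S)-2-[(2E)-4-hydroxy-3-methylbut-2-en-1-yl]-2'-(3-methylbut-2-en-1-yl)-3',4'-didehydro-1',2'-dihydro-ε,ψ-caroten-1'-ol (CNP0409952.1)
Conditions: n-Bu4NF, THF, 0 °C → rt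
Reagents that add atoms: none
Why: Fluoride-mediated desilylation, driven by the strong Si–F bond, should cleave both silyl ethers under conditions that the polyene and the tertiary alcohol tolerate.

**Compound list**

1 | (R)-lavandulol, (2R)-5-methyl-2-(prop-1-en-2-yl)hex-4-en-1-ol | OC[C@H](CC=C(C)C)C(C)=C | starting material
2 | (3R)-3-(bromomethyl)-2,6-dimethylhepta-1,5-diene | BrC[C@H](CC=C(C)C)C(C)=C | intermediate
3 | (2E,5R)-5-(bromomethyl)-2,6-dimethylhepta-2,6-dien-1-ol | BrC[C@H](C/C=C(\C)CO)C(C)=C | intermediate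
4 | tert-butyl{[(2E,5R)-5-(bromomethyl)-2,6-dimethylhepta-2,6-dien-1-yl]oxy}diphenylsilane | BrC[C@H](C/C=C(\C)CO[Si](C(C)(C)C)(c1ccccc1)c1ccccc1)C(C)=C | intermediate
5 | methyl acetoacetate | COC(=O)CC(C)=O | starting material
6 | sodium lithium dianion of methyl acetoacetate | COC(=O)[CH-]C(=O)[CH2-].[Na+].[Li+] | intermediate
7 | methyl (6R)-6-[(2E)-4-(TBDPSO)-3-methylbut-2-en-1-yl]-7-methyl-3-oxooct-7-enoate | COC(=O)CC(=O)CC[C@H](C/C=C(\C)CO[Si](C(C)(C)C)(c1ccccc1)c1ccccc1)C(C)=C | intermediate
8 | methyl (1S,3R)-3-[(2E)-4-(TBDPSO)-3-methylbut-2-en-1-yl]-2,2-dimethyl-6-oxocyclohexane-1-carboxylate (drawn as the cis keto form; C1 is labile) | COC(=O)[C@@H]1C(=O)CC[C@H](C/C=C(\C)CO[Si](C(C)(C)C)(c2ccccc2)c2ccccc2)C1(C)C | intermediate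
9 | methyl (5R)-5-[(2E)-4-(TBDPSO)-3-methylbut-2-en-1-yl]-6,6-dimethyl-2-[(trifluoromethanesulfonyl)oxy]cyclohex-1-ene-1-carboxylate | COC(=O)C1=C(OS(=O)(=O)C(F)(F)F)CC[C@H](C/C=C(\C)CO[Si](C(C)(C)C)(c2ccccc2)c2ccccc2)C1(C)C | intermediate
10 | methyl (5R)-5-[(2E)-4-(TBDPSO)-3-methylbut-2-en-1-yl]-2,6,6-trimethylcyclohex-1-ene-1-carboxylate | COC(=O)C1=C(C)CC[C@H](C/C=C(\C)CO[Si](C(C)(C)C)(c2ccccc2)c2ccccc2)C1(C)C | intermediate
11 | lithium dienolate of 10 (exocyclic C=C(OMe)OLi on C6, exocyclic C5=CH2) | COC([O-])=C1C(=C)CC[C@H](C/C=C(\C)CO[Si](C(C)(C)C)(c2ccccc2)c2ccccc2)C1(C)C.[Li+] | intermediate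
12 | methyl (1R,3R)-3-[(2E)-4-(TBDPSO)-3-methylbut-2-en-1-yl]-2,2-dimethyl-6-methylidenecyclohexane-1-carboxylate | COC(=O)[C@@H]1C(=C)CC[C@H](C/C=C(\C)CO[Si](C(C)(C)C)(c2ccccc2)c2ccccc2)C1(C)C | intermediate
13 | methyl (1R,5R)-5-[(2E)-4-(TBDPSO)-3-methylbut-2-en-1-yl]-2,6,6-trimethylcyclohex-2-ene-1-carboxylate | COC(=O)[C@@H]1C(C)=CC[C@H](C/C=C(\C)CO[Si](C(C)(C)C)(c2ccccc2)c2ccccc2)C1(C)C | intermediate
14 | (1R,5R)-5-[(2E)-4-(TBDPSO)-3-methylbut-2-en-1-yl]-2,6,6-trimethylcyclohex-2-ene-1-carbaldehyde | O=C[C@@H]1C(C)=CC[C@H](C/C=C(\C)CO[Si](C(C)(C)C)(c2ccccc2)c2ccccc2)C1(C)C | intermediate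
15 | ethyl (2E)-4-(diethoxyphosphoryl)-3-methylbut-2-enoate | CCOC(=O)/C=C(C)/CP(=O)(OCC)OCC | starting material
16 | sodium salt of the carbanion of 15 | CCOC(=O)/C=C(C)/[CH-]P(=O)(OCC)OCC.[Na+] | intermediate
17 | ethyl (2E,4E)-5-{(1R,5R)-5-[(2E)-4-(TBDPSO)-3-methylbut-2-en-1-yl]-2,6,6-trimethylcyclohex-2-en-1-yl}-3-methylpenta-2,4-dienoate | CCOC(=O)/C=C(C)/C=C/[C@@H]1C(C)=CC[C@H](C/C=C(\C)CO[Si](C(C)(C)C)(c2ccccc2)c2ccccc2)C1(C)C | intermediate
18 | (2E,4E)-5-{(1R,5R)-5-[(2E)-4-(TBDPSO)-3-methylbut-2-en-1-yl]-2,6,6-trimethylcyclohex-2-en-1-yl}-3-methylpenta-2,4-dien-1-ol | OC/C=C(C)/C=C/[C@@H]1C(C)=CC[C@H](C/C=C(\C)CO[Si](C(C)(C)C)(c2ccccc2)c2ccccc2)C1(C)C | intermediate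
19 | {(2E,4E)-5-[(1R,5R)-5-((2E)-4-(TBDPSO)-3-methylbut-2-en-1-yl)-2,6,6-trimethylcyclohex-2-en-1-yl]-3-methylpenta-2,4-dien-1-yl}triphenylphosphonium bromide | [Br-].c3ccccc3[P+](c4ccccc4)(c5ccccc5)C/C=C(C)/C=C/[C@@H]1C(C)=CC[C@H](C/C=C(\C)CO[Si](C(C)(C)C)(c2ccccc2)c2ccccc2)C1(C)C | intermediate
20 | (3S)-1-(acetoxymercurio)-3-(hydroxymethyl)-2,6-dimethylhept-5-en-2-ol (both C2 epimers) | OC[C@H](CC=C(C)C)C(C)(O)C[Hg]OC(C)=O | intermediate
21 | (2S)-3-methyl-2-(3-methylbut-2-en-1-yl)butane-1,3-diol | OC[C@H](CC=C(C)C)C(C)(C)O | intermediate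
22 | (2R)-3-hydroxy-3-methyl-2-(3-methylbut-2-en-1-yl)butanal | O=C[C@H](CC=C(C)C)C(C)(C)O | intermediate
23 | (2R)-3-methyl-2-(3-methylbut-2-en-1-yl)-3-[(triethylsilyl)oxy]butanal | O=C[C@H](CC=C(C)C)C(C)(C)O[Si](CC)(CC)CC | intermediate
24 | lithium salt of the carbanion of 15 | CCOC(=O)/C=C(C)/[CH-]P(=O)(OCC)OCC.[Li+] | intermediate
25 | ethyl (2E,4E,6S)-3,9-dimethyl-6-{2-[(triethylsilyl)oxy]propan-2-yl}deca-2,4,8-trienoate | CCOC(=O)/C=C(C)/C=C/[C@H](CC=C(C)C)C(C)(C)O[Si](CC)(CC)CC | intermediate
26 | (2E,4E,6S)-3,9-dimethyl-6-{2-[(triethylsilyl)oxy]propan-2-yl}deca-2,4,8-trien-1-ol | OC/C=C(C)/C=C/[C@H](CC=C(C)C)C(C)(C)O[Si](CC)(CC)CC | intermediate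
27 | (2E,4E,6S)-3,9-dimethyl-6-{2-[(triethylsilyl)oxy]propan-2-yl}deca-2,4,8-trienal | O=C/C=C(C)/C=C/[C@H](CC=C(C)C)C(C)(C)O[Si](CC)(CC)CC | intermediate
28 | potassium salt of the carbanion of 15 | CCOC(=O)/C=C(C)/[CH-]P(=O)(OCC)OCC.[K+] | intermediate
29 | ethyl (2E,4E,6E,8E,10S)-3,7,13-trimethyl-10-{2-[(triethylsilyl)oxy]propan-2-yl}tetradeca-2,4,6,8,12-pentaenoate | CCOC(=O)/C=C(C)/C=C/C=C(C)/C=C/[C@H](CC=C(C)C)C(C)(C)O[Si](CC)(CC)CC | intermediate
30 | (2E,4E,6E,8E,10S)-3,7,13-trimethyl-10-{2-[(triethylsilyl)oxy]propan-2-yl}tetradeca-2,4,6,8,12-pentaen-1-ol | OC/C=C(C)/C=C/C=C(C)/C=C/[C@H](CC=C(C)C)C(C)(C)O[Si](CC)(CC)CC | intermediate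
31 | [(2E,4E,6E,8E,10S)-3,7,13-trimethyl-10-{2-[(triethylsilyl)oxy]propan-2-yl}tetradeca-2,4,6,8,12-pentaen-1-yl]triphenylphosphonium bromide | [Br-].c3ccccc3[P+](c4ccccc4)(c5ccccc5)C/C=C(C)/C=C/C=C(C)/C=C/[C@H](CC=C(C)C)C(C)(C)O[Si](CC)(CC)CC | intermediate
32 | (2E,4E,6E)-2,7-dimethylocta-2,4,6-trienedial | O=C/C(C)=C/C=C/C=C(C)/C=O | starting material
33 | (2E,4E,6E,8E,10E,12E,14E,16E,18S)-2,7,11,15,21-pentamethyl-18-{2-[(triethylsilyl)oxy]propan-2-yl}docosa-2,4,6,8,10,12,14,16,20-nonaenal | O=C/C(C)=C/C=C/C=C(C)/C=C/C=C(C)/C=C/C=C(C)/C=C/[C@H](CC=C(C)C)C(C)(C)O[Si](CC)(CC)CC | intermediate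
34 | (2R,6R,2'S)-2-[(2E)-4-(TBDPSO)-3-methylbut-2-en-1-yl]-2'-(3-methylbut-2-en-1-yl)-1'-(TESO)-3',4'-didehydro-1',2'-dihydro-ε,ψ-carotene | CC(C)=CC[C@@H](/C=C/C(C)=C/C=C/C(C)=C/C=C/C(C)=C/C=C/C=C(C)/C=C/C=C(C)/C=C/[C@@H]1C(C)=CC[C@H](C/C=C(\C)CO[Si](C(C)(C)C)(c2ccccc2)c2ccccc2)C1(C)C)C(C)(C)O[Si](CC)(CC)CC | intermediate
35 | (2R,6R,2'S)-2-[(2E)-4-hydroxy-3-methylbut-2-en-1-yl]-2'-(3-methylbut-2-en-1-yl)-3',4'-didehydro-1',2'-dihydro-ε,ψ-caroten-1'-ol (CNP0409952.1) | CC(C)=CC[C@@H](/C=C/C(C)=C/C=C/C(C)=C/C=C/C(C)=C/C=C/C=C(C)/C=C/C=C(C)/C=C/[C@@H]1C(C)=CC[C@H](C/C=C(\C)CO)C1(C)C)C(C)(C)O | target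

**Count and risks**

Total: 24 steps. Longest linear sequence: 14 steps (steps 1–12, 23 and 24).

Step 4. The acid-triggered stage may be unselective: the acid formed with SnCl4 can also protonate the side-chain alkene or ionise its allylic silyl ether, and the tertiary cation can relax by a 1,2-hydride shift from the neighbouring C2–H, which would erode the lavandulol-derived stereocentre. In that case the fallback sets out from keto ester 7, isolated after the alkylation stage, and closes the ring by carbomercuration instead of protonation. Hg(OSO2CF3)2 in MeNO2/CH2Cl2 at −20 °C should add to the 1,1-disubstituted alkene only, and the enol carbon opens the mercurinium ion at the tertiary carbon without a free cation. Treatment with NaCl then gives the chloromercurio keto ester F1, and Bu3SnH replaces the mercury by hydrogen, which returns the route to 8.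

Step 7. Deprotonation of the hindered ester may be slow or incomplete, the dienolate may be protonated at the exocyclic carbon with return to the conjugated ester, or the proton may be delivered to C6 with poor facial selectivity. The fallback sets out from conjugated ester 10 and replaces the strong base by light (photodeconjugation of an α,β-unsaturated ester). Irradiation at 254 nm in hexane with 1,2-dimethylimidazole (0.1 equiv) should cause a 1,5-hydrogen shift from the C5 methyl group, the only γ-hydrogen source cis to the carbonyl group, and give the photodienol F2. The weak base then ketonises the dienol by protonation at C6 under the same steric bias, which returns the route to 12; C6 epimers, if formed, would be separated at this stage.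

Step 10. The phosphonate carbanion may enolise the β,γ-unsaturated aldehyde 14, with epimerisation at C6 or migration of the ring double bond into conjugation with the carbonyl group. The fallback sets out from 14 and uses a neutral stabilised ylide. Ph3P=CHC(O)CH3 in toluene at 80 °C should give the E-enone F3. Addition of CH2=CHMgBr in the presence of CeCl3 then gives the tertiary vinyl carbinol F4 as a mixture of carbinol epimers. Ph3P·HBr in CH2Cl2 converts it with allylic transposition into the phosphonium salt, so the route is rejoined at 19 and compounds 17 and 18 are bypassed.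

Further compounds
F1 | step 4 | methyl (1S,3R)-2-[(chloromercurio)methyl]-3-[(2E)-4-(TBDPSO)-3-methylbut-2-en-1-yl]-2-methyl-6-oxocyclohexane-1-carboxylate (both C2 epimers) | COC(=O)[C@@H]1C(=O)CC[C@H](C/C=C(\C)CO[Si](C(C)(C)C)(c2ccccc2)c2ccccc2)C1(C)C[Hg]Cl
F2 | step 7 | methoxy{(3R)-3-[(2E)-4-(TBDPSO)-3-methylbut-2-en-1-yl]-2,2-dimethyl-6-methylidenecyclohexylidene}methanol (photodienol; enol geometry not specified) | COC(O)=C1C(=C)CC[C@H](C/C=C(\C)CO[Si](C(C)(C)C)(c2ccccc2)c2ccccc2)C1(C)C
F3 | step 10 | (3E)-4-{(1R,5R)-5-[(2E)-4-(TBDPSO)-3-methylbut-2-en-1-yl]-2,6,6-trimethylcyclohex-2-en-1-yl}but-3-en-2-one | CC(=O)/C=C/[C@@H]1C(C)=CC[C@H](C/C=C(\C)CO[Si](C(C)(C)C)(c2ccccc2)c2ccccc2)C1(C)C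
F4 | step 10 | (1E)-1-{(1R,5R)-5-[(2E)-4-(TBDPSO)-3-methylbut-2-en-1-yl]-2,6,6-trimethylcyclohex-2-en-1-yl}-3-methylpenta-1,4-dien-3-ol (both C3 epimers) | C=CC(C)(O)/C=C/[C@@H]1C(C)=CC[C@H](C/C=C(\C)CO[Si](C(C)(C)C)(c2ccccc2)c2ccccc2)C1(C)C
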